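The runs are simulated with made-up constants.

At early times free monomer falls towards a floor much as a first-order lag settles, and the two earlier runs, zeta and theta, differ in their stray impurity.

the same everywhere: free monomer 0.050 M; initiator 0.75 mM

| flask | protic impurity | stray impurity | remark | time |
|---|---|---|---|---|
| zeta | 0.015 M | 0.080 mM | run made earlier |  |
| theta | 0.015 M | 0.32 mM | run made earlier |  |
| flask | 0.0150 M | 0.16 mM |  | 10 min |

| run | time / min | monomer in chains / % | free monomer / % |
|---|---|---|---|
| zeta | 1.33 | 80.8 | 12.8 |
| zeta | 3.00 | 86.0 | 6.1 |
| zeta | 4.00 | 85.2 | 6.3 |
| zeta | 6.00 | 84.5 | 6.2 |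
| zeta | 8.00 | 83.7 | 5.7 |
| zeta | 10.0 | 81.9 | 5.6 |
| theta | 0.833 | 52.9 | 40.4 |
| theta | 1.33 | 69.8 | 22.0 |
| theta | 2.00 | 78.8 | 11.7 |
| theta | 3.00 | 82.8 | 6.8 |
| theta | 4.00 | 84.2 | 6.3 |
| theta | 6.00 | 82.7 | 6.4 |
| theta | 10.0 | 81.2 | 6.1 |

(standard deviation of a reading: 0.3 percentage points)

1. average number of monomer units in a chain (chains begun, living or dead) at 10 min
2. part of the free monomer that has reacted at 10 min

- the average divides the monomer in chains by the number of chains begun, living and dead together
- the earlier runs do not show the number of chains; that part of a forecast is a guess

This is my own reckoning, built one process at a time. Start with the main step and suppose each chain grows from one living end. With living ends steady the fall is pseudo-first-order: [free monomer] minus its floor decays as exp(−t/τ), and the rate constant, the inverse of τ, is proportional to [living end]. The floor reads 5.85%, which gives a conversion of 94.1%.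

Now add the stray impurity. Measured from the charge to 1.33 min, the rate constant is 1.96 min⁻¹ in zeta and 1.33 min⁻¹ in theta, a ratio of 1.47. Suppose stray impurity destroys initiator one for one; the flask is charged with less of it than of initiator, so there it is the limiting reagent of that step. What remains is the active initiator, charged initiator minus stray impurity, 0.590 mM in this flask, and the same subtraction predicts a ratio of 1.56 between the runs. Scaling zeta gives the flask 1.73 min⁻¹, so τ is 0.580 min, and 10 min is far longer than that: I expect the flask's conversion to stand at the floor value.

Last comes a slow leak. Free monomer plus monomer in chains drops 4.6 percentage points in zeta between 3.00 min and 10.0 min, so I read monomer in chains directly at 10 min: 81.6%. If each active initiator begins one chain, which is a guess, the average in the flask is 69.1.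

The forecast agrees on conversion, 94.1% (93.4% to 94.7%), but differs on length, 15 (3 to 70), saying “Chains begun is the guess”.

The flask gives an average of 69.6 units per chain and a conversion of 93.9%.

    protic impurity + free monomer → quenched substrate (k = 0.140 M⁻¹ s⁻¹)
    monomer in chains + living end → free monomer + living end, rate k2*[living end] as long as [monomer in chains] is above zero (k = 0.180 s⁻¹)
    initiator + stray impurity → spent initiator (k = 68000 M⁻¹ s⁻¹)
    free monomer + initiator → living end + monomer in chains (k = 1.70 M⁻¹ s⁻¹)
    free monomer + living end → monomer in chains + living end, rate k5*[living end]*[free monomer] (k = 57.0 M⁻¹ s⁻¹)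

In the flask, stray impurity stood at 0% by 1.00 min, with 1.60 × 10⁻⁴ M of spent initiator formed, while free monomer fell to 23.8%. From 5.00 min to 10.0 min free monomer stayed near 6.08% while protic impurity went from 68.5% to 60.3% of its charge and monomer in chains from 84.5% to 82.0%. Dividing that monomer in chains by the active initiator gives 69.5 for the flask. The neighbour charged with 0.013 M of free monomer held 44.6% in chains, so the same 0.590 mM gives 9.83, and that flask gave 10.0.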